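**Strategy.** The target is cut at the C8–O4' ether bond and the C7–OH bond, back to two free phenols: (E)-sinapyl alcohol (ring A with C7–C9) and dihydrosinapyl alcohol (ring B). One peroxidase-mediated dehydrogenation joins the C8 radical site of the sinapyl unit to O4' of ring B, the only coupling position left on a phenoxyl radical whose C3', C5' and C1' are substituted. Solvent water then adds to C7 of the ring A quinone methide, giving the erythro-rich arylglycerol ether without protecting groups. Ring B is used in excess. Chiral chromatography then delivers the 7R,8S enantiomer.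

Key step: step 2

Remarks: (E)-sinapyl alcohol is used as purchased material, purified on silica before use. Racemic compounds are drawn as the enantiomer that corresponds to the target.

**Step 1**
Reactants: 1 4-allyl-2,6-dimethoxyphenol
Product: 3 dihydrosinapyl alcohol [4-(3-hydroxypropyl)-2,6-dimethoxyphenol], via B-alkyl O-boryl 9-BBN adduct 2 (not isolated)
Conditions: 9-BBN-H (0.5 M in THF, 2.3 equiv), THF, 0 °C → rt, N2; then 3 M aq. NaOH, 30% aq. H2O2, 0 °C → rt; aq. NH4Cl to pH 6, EtOAc
Reagents that add atoms: hydrogen peroxide, OO
Why: Brown hydroboration–oxidation, in which the bulky dialkylborane places boron on the terminal carbon of the allyl group (anti-Markovnikov), a further equivalent is taken up by the phenol as an aryl borinate with loss of H2, and alkaline H2O2 turns C–B into C–OH and frees the phenol; no stereocentre is formed.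

**Step 2**
Reactants: 4 (E)-sinapyl alcohol (1 equiv); 3 dihydrosinapyl alcohol (5 equiv)
Product: 8 racemic erythro-1-(4-hydroxy-3,5-dimethoxyphenyl)-2-[4-(3-hydroxypropyl)-2,6-dimethoxyphenoxy]propane-1,3-diol, via sinapyl phenoxyl radical 5 (not isolated), via ring B phenoxyl radical 6 (not isolated), via quinone methide 7 (not isolated)
Conditions: 4 (in acetone) and 30% aq. H2O2 (1.05 equiv) co-fed by syringe pump over 8 h into 3 and horseradish peroxidase (haem enzyme, cat.) in acetone/0.1 M citrate–phosphate buffer pH 4.5 (1:4), 25 °C; then dil. HCl to pH 3, 2 h; EtOAc; SiO2 chromatography (recovery of 3), then preparative C18 HPLC (MeOH/H2O) to remove the threo isomer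
Reagents that add atoms: water, O
Why: H2O2-activated peroxidase takes one electron and one proton from each phenol, the hydrogen peroxide ending as water; radical 5 carries spin at C8 (its C3 and C5 bear OMe), radical 6 has both ortho carbons and the para carbon substituted and can form a lasting bond only at O4', so their combination gives the C8–O4' ether as the ring A p-quinone methide 7, which is rearomatised by acid-assisted 1,6-addition of solvent water at C7. The closest known reaction type is the dehydrogenative cross-coupling of a monolignol with a 4-alkyl phenol to an arylglycerol β-aryl ether under slow-feed peroxidase conditions, the end-wise mode of lignin growth. No ring is formed. C8 arises from radical combination without any chiral influence and is racemic, while C7 is set relative to C8 by substrate control: in the conformer of 7 that holds C8–H in the plane of the exocyclic C1=C7 bond, the bulky 2,6-dimethoxyaryloxy group covers one face, so water should enter mainly from the other face and give the erythro isomer, the threo isomer being removed by HPLC. The step needs cross-coupling to beat 8–8 and 8–O–4 homo-coupling of 4 and needs water to beat hydroxyl or phenol addition to 7; the blocked ring positions of 3, its five-fold excess, the slow co-feed of 4 and H2O2 that keeps 5 dilute, and water as the bulk medium at acidic pH are what secure this.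

**Step 3**
Reactants: 8 racemic erythro-1-(4-hydroxy-3,5-dimethoxyphenyl)-2-[4-(3-hydroxypropyl)-2,6-dimethoxyphenoxy]propane-1,3-diol
Product: 9 (1R,2S)-1-(4-hydroxy-3,5-dimethoxyphenyl)-2-[4-(3-hydroxypropyl)-2,6-dimethoxyphenoxy]propane-1,3-diol (7R,8S; target)
Conditions: semi-preparative HPLC on silica-coated amylose tris(3,5-dimethylphenylcarbamate), n-hexane/i-PrOH, 25 °C; collection of the 7R,8S enantiomer, to be assigned by comparing its ECD curve with the TDDFT-computed curve
Reagents that add atoms: none
Why: Chromatographic resolution of a racemate on a polysaccharide carbamate chiral stationary phase separates the mirror-image forms by enantioselective adsorption without making or breaking a bond, so the erythro C7/C8 relationship set in step 2 is carried through unchanged.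

**Compound list**
1 | 4-allyl-2,6-dimethoxyphenol | COc1cc(CC=C)cc(OC)c1O | starting material
2 | 9-{3-[4-(9-borabicyclo[3.3.1]nonan-9-yloxy)-3,5-dimethoxyphenyl]propyl}-9-borabicyclo[3.3.1]nonane (B-alkyl O-boryl 9-BBN adduct) | COc1cc(CCCB2C3CCCC2CCC3)cc(OC)c1OB1C2CCCC1CCC2 | intermediate (not isolated)
3 | dihydrosinapyl alcohol, 4-(3-hydroxypropyl)-2,6-dimethoxyphenol | COc1cc(CCCO)cc(OC)c1O | intermediate
4 | (E)-sinapyl alcohol, 4-[(E)-3-hydroxyprop-1-enyl]-2,6-dimethoxyphenol | COc1cc(/C=C/CO)cc(OC)c1O | starting material
5 | sinapyl alcohol phenoxyl radical | COc1cc(/C=C/CO)cc(OC)c1[O] | intermediate (not isolated)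
6 | dihydrosinapyl alcohol phenoxyl radical (ring B radical) | COc1cc(CCCO)cc(OC)c1[O] | intermediate (not isolated)
7 | 4-{3-hydroxy-2-[4-(3-hydroxypropyl)-2,6-dimethoxyphenoxy]propylidene}-2,6-dimethoxycyclohexa-2,5-dien-1-one, ring A quinone methide, racemic at C8 (enantiomer leading to 9 drawn) | COC1=CC(=C[C@H](CO)Oc2c(OC)cc(CCCO)cc2OC)C=C(OC)C1=O | intermediate (not isolated)
8 | racemic erythro-1-(4-hydroxy-3,5-dimethoxyphenyl)-2-[4-(3-hydroxypropyl)-2,6-dimethoxyphenoxy]propane-1,3-diol (7R,8S and 7S,8R in equal parts; 7R,8S enantiomer drawn) | COc1cc([C@@H](O)[C@H](CO)Oc2c(OC)cc(CCCO)cc2OC)cc(OC)c1O | intermediate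
9 | (1R,2S)-1-(4-hydroxy-3,5-dimethoxyphenyl)-2-[4-(3-hydroxypropyl)-2,6-dimethoxyphenoxy]propane-1,3-diol (7R,8S, single enantiomer) | COc1cc([C@@H](O)[C@H](CO)Oc2c(OC)cc(CCCO)cc2OC)cc(OC)c1O | target

Total step count: 3
Longest linear sequence: 3 steps (1 → 3 → 8 → 9)

**Steps most likely to fail**

Step 2. Radical homo-coupling of 4 (8–8 and 8–O–4), disproportionation of the ring B radical and renewed oxidation of the phenolic product may outrun the cross-coupling, and hydration of the quinone methide may be slow or poorly erythro-selective. The fallback builds the same C8–O4' ether by polar, stepwise chemistry, setting out from 3 and coming back at 8. Phenol 3 is O-alkylated with ethyl bromoacetate (BrCC(=O)OCC; K2CO3, acetone, reflux; the phenoxide reacts, the aliphatic hydroxyl does not) to give ethyl 2-[4-(3-hydroxypropyl)-2,6-dimethoxyphenoxy]acetate F1. Its dianion (LiN(i-Pr)2, 2.2 equiv, THF, −78 °C; the side-chain hydroxyl is carried as the lithium alkoxide) is added to purchased 4-(benzyloxy)-3,5-dimethoxybenzaldehyde (COc1cc(C=O)cc(OC)c1OCc1ccccc1). This ester aldol addition is expected to favour the erythro adduct; after removal of the threo isomer on silica it gives racemic ethyl erythro-3-[4-(benzyloxy)-3,5-dimethoxyphenyl]-3-hydroxy-2-[4-(3-hydroxypropyl)-2,6-dimethoxyphenoxy]propanoate F2. LiAlH4 (THF, 0 °C) then reduces the ester to racemic erythro-1-[4-(benzyloxy)-3,5-dimethoxyphenyl]-2-[4-(3-hydroxypropyl)-2,6-dimethoxyphenoxy]propane-1,3-diol F3. Hydrogenolysis (H2, 1 atm, Pd/C (palladium metal on carbon), EtOAc/EtOH, rt) removes the benzyl ether and returns 8.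

Step 3. Enantiomer discrimination on the chiral phase may be too weak at preparative loading, so the bands overlap. The fallback is a classical resolution through covalent diastereomers, setting out from 8 and coming back at 9. Compound 8 is acylated at the phenol and at both primary hydroxyls with (1S,4R)-camphanic chloride (ClC(=O)[C@@]12CC[C@@](C)(C(=O)O1)C2(C)C; 3.3 equiv, pyridine/CH2Cl2, 0 °C). The hindered benzylic C7–OH is meant to stay free, so that the later base treatment cannot expel a C7 ester through a quinone methide and scramble C7. The two diastereomers are separated on silica gel or by fractional crystallisation: the 4-O,9-O,9'-O-tris[(1S,4R)-camphanoyl] derivative of 9 F4 and the 4-O,9-O,9'-O-tris[(1S,4R)-camphanoyl] derivative of the 7S,8R enantiomer F5. A crystal of either would also allow the configuration to be assigned by X-ray analysis against the known auxiliary. Methanolysis of F4 (K2CO3 cat., MeOH, 0 °C → rt) gives 9.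

Step 1. The phenol may consume B–H and leave the hydroboration incomplete, and the electron-rich phenolate may be oxidised during the alkaline peroxide treatment. The fallback does not functionalise the allyl group; it saturates the alkene of the other monomer, setting out from 4 and coming back at 3. Hydrogenation of 4 (H2, 1 atm, Pd/C (palladium metal on carbon), EtOAc, rt, stopped after one equivalent of H2 to avoid allylic C–O hydrogenolysis) gives 3 directly, so no further compound arises (F0).

**Further compounds**
F1 | step 2 | ethyl 2-[4-(3-hydroxypropyl)-2,6-dimethoxyphenoxy]acetate | CCOC(=O)COc1c(OC)cc(CCCO)cc1OC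
F2 | step 2 | racemic ethyl erythro-3-[4-(benzyloxy)-3,5-dimethoxyphenyl]-3-hydroxy-2-[4-(3-hydroxypropyl)-2,6-dimethoxyphenoxy]propanoate (enantiomer matching 9 drawn) | COc1cc([C@@H](O)[C@H](C(=O)OCC)Oc2c(OC)cc(CCCO)cc2OC)cc(OC)c1OCc1ccccc1
F3 | step 2 | racemic erythro-1-[4-(benzyloxy)-3,5-dimethoxyphenyl]-2-[4-(3-hydroxypropyl)-2,6-dimethoxyphenoxy]propane-1,3-diol (enantiomer matching 9 drawn) | COc1cc([C@@H](O)[C@H](CO)Oc2c(OC)cc(CCCO)cc2OC)cc(OC)c1OCc1ccccc1
F4 | step 3 | 4-O,9-O,9'-O-tris[(1S,4R)-camphanoyl] derivative of 9 | COc1cc([C@@H](O)[C@H](COC(=O)[C@@]34CC[C@@](C)(C(=O)O3)C4(C)C)Oc2c(OC)cc(CCCOC(=O)[C@@]34CC[C@@](C)(C(=O)O3)C4(C)C)cc2OC)cc(OC)c1OC(=O)[C@@]12CC[C@@](C)(C(=O)O1)C2(C)C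
F5 | step 3 | 4-O,9-O,9'-O-tris[(1S,4R)-camphanoyl] derivative of the 7S,8R enantiomer | COc1cc([C@H](O)[C@@H](COC(=O)[C@@]34CC[C@@](C)(C(=O)O3)C4(C)C)Oc2c(OC)cc(CCCOC(=O)[C@@]34CC[C@@](C)(C(=O)O3)C4(C)C)cc2OC)cc(OC)c1OC(=O)[C@@]12CC[C@@](C)(C(=O)O1)C2(C)C
F0 | step 1 | none | none
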